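Ring B is traced back to a prochiral spiro-cyclobutanone (chamigrane numbering): spiro C6, its two methylene neighbours C1 and C5, and C2 as carbonyl carbon. The key step, a nickel-catalysed insertion of 1-(trimethylsilyl)propyne into one of the two enantiotopic acyl–CH2 bonds, expands this ring by two atoms (C3 with its methyl, and C4) and fixes the configuration of C6. It exploits the fact that C1 and C5 of ring B are both CH2 groups on C6 and that C2 lies β to C6. The cyclobutanone is grown on the hindered carbonyl of ketoisophorone, which already holds C7–C11 of ring A. The C2 carbonyl then guides chlorine and bromine into ring B; enone chemistry completes ring A.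

Key step: step 5

Remark: chamigrane numbering is used for all spiro compounds (C1–C5 ring B, C6 spiro, C7–C11 ring A, C14 on C7, C15 on C3) and CIP descriptors refer to these locants; the ligand antipode in step 5 that gives (6R)-7 would be fixed by a screen.

Step 1
Reactants: 1 ketoisophorone (2,6,6-trimethylcyclohex-2-ene-1,4-dione)
Product: 2 7,9,9-trimethyl-1,4-dioxaspiro[4.5]dec-6-en-8-one
Conditions: HOCH2CH2OH, TsOH (cat.), benzene, reflux, Dean–Stark trap
Reagents that add atoms: ethylene glycol, OCCO
Why: Acid-catalysed ketalisation should take the less hindered carbonyl (future C9, flanked by CH and CH2) and leave the carbonyl between the quaternary carbon and the methyl-bearing alkene carbon (future C6) free; no stereocentre is formed.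

Step 2
Reactants: 2 7,9,9-trimethyl-1,4-dioxaspiro[4.5]dec-6-en-8-one
Product: 3 7,9,9-trimethyl-8-methylidene-1,4-dioxaspiro[4.5]dec-6-ene
Conditions: Ph3PCH3Br, KOtBu, toluene, 90 °C
Reagents that add atoms: methyltriphenylphosphonium bromide, C[P+](c1ccccc1)(c1ccccc1)c1ccccc1.[Br-]
Why: Wittig methylenation of a hindered but non-enolisable enone carbonyl should give the diene under forcing, salt-free conditions; no stereocentre is formed.

Step 3
Reactants: 3 7,9,9-trimethyl-8-methylidene-1,4-dioxaspiro[4.5]dec-6-ene
Product: 4 racemic 1,1-dichloro-5,13,13-trimethyl-8,11-dioxadispiro[3.2.4^7.2^4]tridec-5-en-2-one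
Conditions: Cl3CCOCl, Zn–Cu couple, Et2O/DME, 25 °C
Reagents that add atoms: trichloroacetyl chloride, ClC(Cl)(Cl)C(Cl)=O
Why: Dichloroketene [2+2] cycloaddition should occur at the terminal methylidene of the diene, the carbonyl carbon bonding to CH2 and CCl2 to the carbon that can carry tertiary allylic positive charge; the transient stereocentre at the new spiro carbon forms as a racemate and is erased in step 4.

Step 4
Reactants: 4 racemic 1,1-dichloro-5,13,13-trimethyl-8,11-dioxadispiro[3.2.4^7.2^4]tridec-5-en-2-one
Product: 5 5,13,13-trimethyl-8,11-dioxadispiro[3.2.4^7.2^4]tridec-5-en-2-one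
Conditions: Zn dust, AcOH, 25 °C
Reagents that add atoms: none
Why: Zinc reduction of the α,α-dichloroketone should remove both chlorines and leave an achiral cyclobutanone whose two CH2–C(=O) bonds are enantiotopic.

Step 5
Reactants: 5 5,13,13-trimethyl-8,11-dioxadispiro[3.2.4^7.2^4]tridec-5-en-2-one; 6 trimethyl(prop-1-yn-1-yl)silane
Product: 7 (6R)-9,9-(ethane-1,2-diyldioxy)-3,7,11,11-tetramethyl-4-(trimethylsilyl)spiro[5.5]undeca-3,7-dien-2-one
Conditions: 6 (3 equiv), Ni(cod)2 (10 mol%), enantiopure N,N-bis(1-phenylethyl)dinaphtho[2,1-d:1',2'-f][1,3,2]dioxaphosphepin-4-amine (20 mol%; the diastereomer with both stereocentres opposite in descriptor to the axis, of the handedness required for (6R)-7), toluene, 90 °C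
Reagents that add atoms: none
Why: Zerovalent nickel should couple the cyclobutanone carbonyl and the alkyne by oxidative cyclisation to a spiro oxanickelacyclopentene, which opens by strain-driven β-carbon elimination of one acyl–CH2 bond and closes by C(sp2)–C(sp3) reductive elimination. The closest known reaction is the nickel-catalysed intermolecular insertion of internal alkynes into 3,3-disubstituted cyclobutanones; the asymmetric induction is modelled on nickel/phosphoramidite desymmetrisations of such cyclobutanones by alkene insertion. Ring B is closed by a formal (4+2) ring expansion of the four-membered ring by two atoms, C3 and C4 being inserted between C2 and C5. The only new stereocentre, spiro C6, is set by the chiral ligand, which selects one of the two enantiotopic acyl–CH2 bonds for cleavage; the two other substituents on C6 (sp2 C7 and quaternary C11) differ strongly in size. The step needs methyl next to the carbonyl, which the silyl group secures because it prefers the nickel-bound alkyne carbon, so that the methyl-bearing carbon bonds to the carbonyl carbon. It also needs the ring A alkene to stay a spectator, which its trisubstituted, doubly flanked position should secure.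

Step 6
Reactants: 7 (6R)-9,9-(ethane-1,2-diyldioxy)-3,7,11,11-tetramethyl-4-(trimethylsilyl)spiro[5.5]undeca-3,7-dien-2-one
Product: 8 (2R,6R)-9,9-(ethane-1,2-diyldioxy)-3,7,11,11-tetramethyl-4-(trimethylsilyl)spiro[5.5]undeca-3,7-dien-2-ol
Conditions: (S)-1-methyl-3,3-diphenyltetrahydro-1H,3H-pyrrolo[1,2-c][1,3,2]oxazaborole [(S)-Me-CBS] (20 mol%), BH3·SMe2, THF, −20 °C
Reagents that add atoms: none
Why: CBS reduction with the substituted alkenyl carbon C3 as the large group should give the (2R) allylic alcohol under catalyst control, with the hydroxyl on the ring B face remote from C7.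

Step 7
Reactants: 8 (2R,6R)-9,9-(ethane-1,2-diyldioxy)-3,7,11,11-tetramethyl-4-(trimethylsilyl)spiro[5.5]undeca-3,7-dien-2-ol
Product: 9 (2S,6S)-2-chloro-9,9-(ethane-1,2-diyldioxy)-3,7,11,11-tetramethyl-4-(trimethylsilyl)spiro[5.5]undeca-3,7-diene
Conditions: PPh3, Cl3CC(O)CCl3, CH2Cl2, 0 °C
Reagents that add atoms: hexachloroacetone, ClC(Cl)(Cl)C(=O)C(Cl)(Cl)Cl
Why: Appel-type chlorination should displace the alkoxyphosphonium group by SN2 with inversion, placing chlorine on the C7 face (2S), while the fully substituted, silylated C4 blocks SN2′ attack.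

Step 8
Reactants: 9 (2S,6S)-2-chloro-9,9-(ethane-1,2-diyldioxy)-3,7,11,11-tetramethyl-4-(trimethylsilyl)spiro[5.5]undeca-3,7-diene
Product: 10 (2S,6S)-2-chloro-3,7,11,11-tetramethyl-4-(trimethylsilyl)spiro[5.5]undeca-3,7-dien-9-one
Conditions: pyridinium p-toluenesulfonate (cat.), acetone/H2O, 50 °C
Reagents that add atoms: water, O
Why: Mild acid hydrolysis of the allylic dioxolane should release the ring A enone without ionising the secondary allylic chloride; no stereocentre is touched.

Step 9
Reactants: 10 (2S,6S)-2-chloro-3,7,11,11-tetramethyl-4-(trimethylsilyl)spiro[5.5]undeca-3,7-dien-9-one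
Product: 12 (2S,6R,10R)-10-bromo-2-chloro-3,7,11,11-tetramethyl-4-(trimethylsilyl)spiro[5.5]undeca-3,7-dien-9-one, via silyl dienol ether 11 (not isolated)
Conditions: LiN(i-Pr)2, Me3SiCl, THF, −78 °C; then NBS, THF, −78 → 0 °C
Reagents that add atoms: N-bromosuccinimide, O=C1CCC(=O)N1Br; chlorotrimethylsilane, C[Si](C)(C)Cl (silyl group in 11 only)
Why: Kinetic α′-deprotonation of the enone with in situ silylation should give the cross-conjugated silyl dienol ether, which NBS brominates at C10; bromine is expected equatorial and cis to C1 (trans to the axial C5 methylene on C6), and C10 stays epimerisable through the enol under the acid of step 10.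

Step 10
Reactants: 12 (2S,6R,10R)-10-bromo-2-chloro-3,7,11,11-tetramethyl-4-(trimethylsilyl)spiro[5.5]undeca-3,7-dien-9-one
Product: 14 (2S,3S,6R,10R)-3,10-dibromo-2-chloro-3,7,11,11-tetramethylspiro[5.5]undec-7-en-9-one, via desilylated alkene 13 (not isolated)
Conditions: HBr (gas, excess), CH2Cl2, −30 → 0 °C
Reagents that add atoms: hydrogen bromide, Br
Why: Ipso-protonation of the vinylsilane and loss of Me3SiBr (protodesilylation) should give the C3=C4 alkene, and Markovnikov hydrobromination through the tertiary C3 cation should deliver bromide anti to the pseudoaxial, bridging C2 chlorine (trans-diaxial 2-Cl/3-Br, 3S).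

Step 11
Reactants: 14 (2S,3S,6R,10R)-3,10-dibromo-2-chloro-3,7,11,11-tetramethylspiro[5.5]undec-7-en-9-one
Product: 16 (2S,3S,6R,10R)-3,10-dibromo-2-chloro-3,11,11-trimethyl-7-methylidenespiro[5.5]undecan-9-one, via silyl dienol ether 15 (not isolated)
Conditions: Me3SiOTf, Et3N, CH2Cl2, 0 → 25 °C; then oxalic acid, THF/H2O, 0 °C
Reagents that add atoms: trimethylsilyl trifluoromethanesulfonate, C[Si](C)(C)OS(=O)(=O)C(F)(F)F (silyl group in 15 only)
Why: Equilibrating soft enolisation should remove a proton from the unhindered C14 methyl to give the through-conjugated silyl dienol ether, and kinetic α-protonation at C8 on mild hydrolysis should leave the deconjugated ketone with the exocyclic methylidene (enone deconjugation via a dienol ether).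

Step 12
Reactants: 16 (2S,3S,6R,10R)-3,10-dibromo-2-chloro-3,11,11-trimethyl-7-methylidenespiro[5.5]undecan-9-one
Product: 17 isoobtusol, (2S,3S,6R,9S,10R)-3,10-dibromo-2-chloro-3,11,11-trimethyl-7-methylidenespiro[5.5]undecan-9-ol
Conditions: i-Bu2AlH, CH2Cl2, −78 °C
Reagents that add atoms: none
Why: Hydride reduction should occur from the equatorial direction because the axial C11 methyl blocks the axial trajectory, giving the axial (9S) alcohol cis to the equatorial C10 bromine.

Step 13
Reactants: 17 isoobtusol
Product: 18 9-acetylisoobtusol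
Conditions: Ac2O, pyridine, 4-(dimethylamino)pyridine (cat.), CH2Cl2, 0 → 25 °C
Reagents that add atoms: acetic anhydride, CC(=O)OC(C)=O
Why: Nucleophile-catalysed acetylation of the secondary axial alcohol should proceed without touching any stereocentre or the tertiary bromide.

Compound list

1 | ketoisophorone (2,6,6-trimethylcyclohex-2-ene-1,4-dione) | CC1=CC(=O)CC(C)(C)C1=O | starting material
2 | 7,9,9-trimethyl-1,4-dioxaspiro[4.5]dec-6-en-8-one | CC1=CC2(CC(C)(C)C1=O)OCCO2 | intermediate
3 | 7,9,9-trimethyl-8-methylidene-1,4-dioxaspiro[4.5]dec-6-ene | C=C1C(C)=CC2(CC1(C)C)OCCO2 | intermediate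
4 | racemic 1,1-dichloro-5,13,13-trimethyl-8,11-dioxadispiro[3.2.4^7.2^4]tridec-5-en-2-one (CCl2 bonded to the new spiro carbon) | O=C1CC2(C(C)=CC3(CC2(C)C)OCCO3)C1(Cl)Cl | intermediate
5 | 5,13,13-trimethyl-8,11-dioxadispiro[3.2.4^7.2^4]tridec-5-en-2-one (achiral spiro-cyclobutanone) | O=C1CC2(C1)C(C)=CC1(CC2(C)C)OCCO1 | intermediate
6 | trimethyl(prop-1-yn-1-yl)silane | CC#C[Si](C)(C)C | starting material
7 | (6R)-9,9-(ethane-1,2-diyldioxy)-3,7,11,11-tetramethyl-4-(trimethylsilyl)spiro[5.5]undeca-3,7-dien-2-one | CC1=CC3(OCCO3)CC(C)(C)[C@@]12CC([Si](C)(C)C)=C(C)C(=O)C2 | intermediate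
8 | (2R,6R)-9,9-(ethane-1,2-diyldioxy)-3,7,11,11-tetramethyl-4-(trimethylsilyl)spiro[5.5]undeca-3,7-dien-2-ol | CC1=CC3(OCCO3)CC(C)(C)[C@@]12CC([Si](C)(C)C)=C(C)[C@H](O)C2 | intermediate
9 | (2S,6S)-2-chloro-9,9-(ethane-1,2-diyldioxy)-3,7,11,11-tetramethyl-4-(trimethylsilyl)spiro[5.5]undeca-3,7-diene | CC1=CC3(OCCO3)CC(C)(C)[C@@]12CC([Si](C)(C)C)=C(C)[C@@H](Cl)C2 | intermediate
10 | (2S,6S)-2-chloro-3,7,11,11-tetramethyl-4-(trimethylsilyl)spiro[5.5]undeca-3,7-dien-9-one | CC1=CC(=O)CC(C)(C)[C@@]12CC([Si](C)(C)C)=C(C)[C@@H](Cl)C2 | intermediate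
11 | (2S,6R)-2-chloro-3,7,11,11-tetramethyl-4-(trimethylsilyl)-9-(trimethylsilyloxy)spiro[5.5]undeca-3,7,9-triene | CC1=CC(O[Si](C)(C)C)=CC(C)(C)[C@@]12CC([Si](C)(C)C)=C(C)[C@@H](Cl)C2 | intermediate (not isolated)
12 | (2S,6R,10R)-10-bromo-2-chloro-3,7,11,11-tetramethyl-4-(trimethylsilyl)spiro[5.5]undeca-3,7-dien-9-one | CC1=CC(=O)[C@H](Br)C(C)(C)[C@@]12CC([Si](C)(C)C)=C(C)[C@@H](Cl)C2 | intermediate
13 | (2S,6R,10R)-10-bromo-2-chloro-3,7,11,11-tetramethylspiro[5.5]undeca-3,7-dien-9-one | CC1=CC(=O)[C@H](Br)C(C)(C)[C@@]12CC=C(C)[C@@H](Cl)C2 | intermediate (not isolated)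
14 | (2S,3S,6R,10R)-3,10-dibromo-2-chloro-3,7,11,11-tetramethylspiro[5.5]undec-7-en-9-one | CC1=CC(=O)[C@H](Br)C(C)(C)[C@@]12CC[C@](C)(Br)[C@@H](Cl)C2 | intermediate
15 | (2S,3S,6R,10R)-3,10-dibromo-2-chloro-3,11,11-trimethyl-7-methylidene-9-(trimethylsilyloxy)spiro[5.5]undec-8-ene | C=C1C=C(O[Si](C)(C)C)[C@H](Br)C(C)(C)[C@@]12CC[C@](C)(Br)[C@@H](Cl)C2 | intermediate (not isolated)
16 | (2S,3S,6R,10R)-3,10-dibromo-2-chloro-3,11,11-trimethyl-7-methylidenespiro[5.5]undecan-9-one | C=C1CC(=O)[C@H](Br)C(C)(C)[C@@]12CC[C@](C)(Br)[C@@H](Cl)C2 | intermediate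
17 | isoobtusol, (2S,3S,6R,9S,10R)-3,10-dibromo-2-chloro-3,11,11-trimethyl-7-methylidenespiro[5.5]undecan-9-ol | C=C1C[C@H](O)[C@H](Br)C(C)(C)[C@@]12CC[C@](C)(Br)[C@@H](Cl)C2 | intermediate
18 | 9-acetylisoobtusol, (2S,3S,6R,9S,10R)-3,10-dibromo-2-chloro-3,11,11-trimethyl-7-methylidenespiro[5.5]undecan-9-yl acetate | C=C1C[C@H](OC(C)=O)[C@H](Br)C(C)(C)[C@@]12CC[C@](C)(Br)[C@@H](Cl)C2 | target

Total step count: 13. Longest linear sequence: 13 steps (from ketoisophorone).

Steps most likely to fail

Step 5. The two enantiotopic acyl–CH2 bonds may be cleaved without sufficient discrimination, or alkyne oligomerisation and rearrangement of the β-vinyl cyclobutanone may outrun insertion. Fallback: from 5 the insertion is run with the achiral catalyst Ni(cod)2/PCy3 (toluene, 100 °C), which should give 7 together with its enantiomer, the (6S)-silyl enone F1. Reduction of this racemate with the (S)-Me-CBS catalyst and BH3·SMe2 as in step 6 should fix C2 as R in both series and so turn the enantiomers into diastereomers, 8 and the (2R,6S) alcohol F2. These would be separated by chromatography, and the route is rejoined at 8.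

Step 10. Under strong acid the secondary allylic chloride may ionise and exchange halide before the alkene is protonated, or the tertiary cation may be captured without facial control or lose a proton. Fallback: from 12 the vinylsilane is cleaved with CF3CO2H (CH2Cl2, 0 °C) and the alkene 13 is isolated. Mukaiyama hydration (Co(acac)2, PhSiH3, O2, i-PrOH) should then give the tertiary alcohol F3 as a mixture of C3 epimers. Me3SiBr (CH2Cl2, −40 °C) should convert F3 into the tertiary bromide through the chlorine-bridged cation generated from a saturated precursor, which returns to the route at 14.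

Step 11. Enolisation may go toward C10 instead of C14, or the deconjugated ketone may re-conjugate during hydrolysis. Fallback: from 14, acid-catalysed enol acetylation (Ac2O, HClO4 cat., EtOAc, 25 °C) should give the dienol acetate F4. NaBH4 (EtOH/THF, 0 °C) should cleave the enol ester, the dienolate is protonated at C8, and the ketone 16 formed in the flask is reduced before it can re-conjugate. This returns to the route at 17 and leaves out step 12.

Further compounds
F1 | step 5 | (6S)-9,9-(ethane-1,2-diyldioxy)-3,7,11,11-tetramethyl-4-(trimethylsilyl)spiro[5.5]undeca-3,7-dien-2-one | CC1=CC3(OCCO3)CC(C)(C)[C@]12CC([Si](C)(C)C)=C(C)C(=O)C2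
F2 | step 5 | (2R,6S)-9,9-(ethane-1,2-diyldioxy)-3,7,11,11-tetramethyl-4-(trimethylsilyl)spiro[5.5]undeca-3,7-dien-2-ol | CC1=CC3(OCCO3)CC(C)(C)[C@]12CC([Si](C)(C)C)=C(C)[C@H](O)C2
F3 | step 10 | (2S,6R,10R)-10-bromo-2-chloro-3-hydroxy-3,7,11,11-tetramethylspiro[5.5]undec-7-en-9-one (both C3 epimers) | CC1=CC(=O)[C@H](Br)C(C)(C)[C@@]12CCC(C)(O)[C@@H](Cl)C2
F4 | step 11 | (2S,3S,6R,10R)-3,10-dibromo-2-chloro-3,11,11-trimethyl-7-methylidenespiro[5.5]undec-8-en-9-yl acetate | C=C1C=C(OC(C)=O)[C@H](Br)C(C)(C)[C@@]12CC[C@](C)(Br)[C@@H](Cl)C2
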